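Ring A hides a butenolide. Cutting C3–C4 and handing the acyl carbon C3 back to the oxygen on C10 turns the bridged C19–O–C10 γ-lactone and the C3 acetoxy carbon of the 6-oxabicyclo[3.2.1]octane into a γ-methylbutenolide that hangs on C5 beside a plain C4 propionate ester. In the forward sense one base treatment moves C3 from oxygen to the C4 enolate carbon (closing ring A) while the released C10 alkoxide captures C19 (closing the lactone), fixing quaternary C4. The precursor 20 is this butenolide ester, joined through C6–C7 to the ketal-protected methylidenebicyclo[3.2.1]octane. It comes from a radical tandem cyclisation, a decarboxylative Giese addition and an amine-catalysed Mukaiyama–Michael reaction.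

Key step: step 16

Numbering and shorthand: kaurane-type locants are used throughout.
- C8 is the quaternary bridgehead, C9 the ketone, C13 the bridgehead CH, and C16=C17 the methylidene.
- C7–C6 is the linker and C5 the ring A methine.
- C4 is the quaternary carbon bearing methyl C18 and carbonyl C19.
- C10 is the oxygenated carbon bearing methyl C20, and C1–C3 are the rest of ring A.
- Bic = (1S,5R)-6-methylidenespiro[bicyclo[3.2.1]octane-2,2'-[1,3]dioxolan]-1-yl.
- In names of the lactone core, O6 is bonded to C5 (= C10) and C7 (= C19), so the enone is an oct-3-ene-2,7-dione.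

Assumption: the syn preference known for 5-methyl-2-silyloxyfuran and β-alkyl enals under imidazolidinone catalysis is taken to hold for enal 13, with no disturbance from the remote centres C8 and C13.

Step 1
Reactants: 1 ethyl acetoacetate; 2 allyl bromide
Product: 3 ethyl 3-oxohept-6-enoate
Conditions: NaH, THF, 0 °C; n-BuLi, 0 °C; 2, 0 °C to rt; then 1 M HCl
Reagents that add atoms: none
Why: γ-Alkylation of the acetoacetate dianion, in which the more basic terminal carbanion is the one alkylated by the allylic halide.

Step 2
Reactants: 3 ethyl 3-oxohept-6-enoate; 2 allyl bromide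
Product: 4 ethyl 2-allyl-3-oxohept-6-enoate (racemic)
Conditions: K2CO3, acetone, reflux
Reagents that add atoms: none
Why: Acetoacetic ester C-alkylation of the stabilised enolate with one equivalent of halide; the new centre (future C8) is racemic and is erased as a radical in step 3.

Step 3
Reactants: 4 ethyl 2-allyl-3-oxohept-6-enoate
Product: 5 racemic ethyl (1R*,5R*)-6-methylidene-2-oxobicyclo[3.2.1]octane-1-carboxylate
Conditions: Mn(OAc)3·2H2O (2.1 equiv), Cu(OAc)2·H2O (1 equiv), AcOH, 25 °C
Reagents that add atoms: none
Why: Oxidative free-radical tandem cyclisation in which trivalent manganese generates the C8 radical, this closes 6-endo onto the butenyl alkene (C8–C14), the C13 radical closes 5-exo onto the allyl group (C13–C16) and divalent copper oxidises the primary C17 radical to the exocyclic alkene, the one-carbon bridge allowing only one relative configuration at C8 and C13.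

Step 4
Reactants: 5 racemic keto ester
Product: 6 ethyl (1R,5R)-6-methylidene-2-oxobicyclo[3.2.1]octane-1-carboxylate
Conditions: preparative SFC, amylose tris(3,5-dimethylphenylcarbamate) on silica, CO2/i-PrOH, 35 °C
Reagents that add atoms: none
Why: Physical resolution by chiral-phase chromatography, routine for neutral keto esters, which fixes the absolute configuration at C8 and C13 because only two enantiomers exist, the collected fraction being assigned by anomalous-dispersion X-ray analysis of a crystalline derivative of acid 8.

Step 5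
Reactants: 6 (1R,5R)-keto ester
Product: 7 ethyl (1R,5R)-6-methylidenespiro[bicyclo[3.2.1]octane-2,2'-[1,3]dioxolane]-1-carboxylate
Conditions: (TMSOCH2)2, TMSOTf (5 mol%), CH2Cl2, −78 to −20 °C; pyridine quench
Reagents that add atoms: 1,2-bis(trimethylsilyloxy)ethane C[Si](C)(C)OCCO[Si](C)(C)C
Why: Silyl-triflate-catalysed ketalisation with the bis-silyl ether of glycol, driven by disiloxane formation, works on hindered ketones at low temperature and so avoids acid-induced migration of the C16=C17 alkene.

Step 6
Reactants: 7 ketal ester
Product: 8 (1R,5R)-6-methylidenespiro[bicyclo[3.2.1]octane-2,2'-[1,3]dioxolane]-1-carboxylic acid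
Conditions: KOH, EtOH–H2O, reflux; then KHSO4 (aq) to pH 4, 0 °C
Reagents that add atoms: potassium hydroxide [K+].[OH-]
Why: Saponification, safe here because the ketal removes the retro-Claisen pathway of the non-enolisable β-keto ester and both ketal and alkene are inert to hydroxide.

Step 7
Reactants: 8 ketal acid; 9 methyl acrylate
Product: 10 methyl 3-Bic-propanoate
Conditions: [Ir(dF(CF3)ppy)2(dtbbpy)]PF6 (1 mol%), K2HPO4, DMF, blue LEDs, rt
Reagents that add atoms: none
Why: Photoredox decarboxylative Giese addition in which the oxidised carboxylate loses CO2, the nucleophilic tertiary C8 bridgehead radical adds to the free terminus of the acrylate (C8–C7) and the adduct radical is reduced and protonated, C8 being retained because a bridgehead radical cannot invert and C16=C17 lying out of reach of both radicals.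

Step 8
Reactants: 10 methyl 3-Bic-propanoate
Product: 11 3-Bic-propanal
Conditions: i-Bu2AlH (1.05 equiv), CH2Cl2, −78 °C; then H2O
Reagents that add atoms: none
Why: Partial ester reduction, in which the aluminium hemiacetal is stable at −78 °C and releases the C5 aldehyde only on work-up.

Step 9
Reactants: 11 3-Bic-propanal; 12 (triphenylphosphoranylidene)acetaldehyde
Product: 13 (E)-5-Bic-pent-2-enal
Conditions: toluene, 80 °C
Reagents that add atoms: none
Why: Wittig olefination with a stabilised ylide, which adds C4 and C19 and should give the (E)-enal under thermodynamic control.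

Step 10
Reactants: 14 α-angelica lactone
Product: 15 5-methyl-2-(trimethylsilyloxy)furan
Conditions: TMSCl, Et3N, Et2O, 0 °C to rt; distillation
Reagents that add atoms: chlorotrimethylsilane C[Si](C)(C)Cl
Why: Soft enolisation and O-silylation, since loss of a proton from the lactone α-CH2 gives the aromatic 2-oxidofuran, which the chlorosilane traps on oxygen.

Step 11
Reactants: 13 (E)-5-Bic-pent-2-enal; 15 5-methyl-2-(trimethylsilyloxy)furan
Product: 16 (3S)-5-Bic-3-[(2R)-2-methyl-5-oxo-2,5-dihydrofuran-2-yl]pentanal
Conditions: (2R,5R)-5-benzyl-2-tert-butyl-3-methylimidazolidin-4-one (20 mol%), 2,4-dinitrobenzoic acid (20 mol%), CH2Cl2–H2O, −60 °C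
Reagents that add atoms: none
Why: Iminium-catalysed vinylogous Mukaiyama–Michael addition in which the benzyl and tert-butyl groups cover one face of the (E)-iminium ion so that the furan bonds to the Si face of C5 (5S), and the furan stacks under the iminium with its methyl group pointing away from C4 and its silyloxy edge turned away from the C6 chain, the syn topicity that sets C10.

Step 12
Reactants: 16 butenolide aldehyde
Product: 17 (3S)-5-Bic-2-methylidene-3-[(2S)-2-methyl-5-oxo-2,5-dihydrofuran-2-yl]pentanal (C10 unchanged in space; descriptor changes by priority)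
Conditions: aq. HCHO (37%), pyrrolidine (10 mol%), propionic acid (10 mol%), i-PrOH, 45 °C
Reagents that add atoms: formaldehyde C=O
Why: Amine-catalysed α-methylenation (Mannich condensation and elimination) brings in C18 without any strong base, so no C4 ester enolate meets the butenolide before the key step.

Step 13
Reactants: 17 α-methylidene aldehyde
Product: 18 (2RS,3S)-5-Bic-2-methyl-3-[(2S)-2-methyl-5-oxo-2,5-dihydrofuran-2-yl]pentanal
Conditions: Hantzsch ester (diethyl 2,6-dimethyl-1,4-dihydropyridine-3,5-dicarboxylate, 1.1 equiv), dibenzylammonium trifluoroacetate (10 mol%), THF, rt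
Reagents that add atoms: none
Why: Organocatalytic conjugate transfer hydrogenation activates only the enal as its iminium ion, so hydride goes to C18 while the butenolide and C16=C17 stay intact, and the C4 epimer mixture is harmless because step 16 planarises C4.

Step 14
Reactants: 18 α-methyl aldehyde
Product: 19 (2RS,3S)-5-Bic-2-methyl-3-[(2S)-2-methyl-5-oxo-2,5-dihydrofuran-2-yl]pentanoic acid
Conditions: NaClO2, NaH2PO4, 2-methyl-2-butene, t-BuOH–H2O, 0 °C to rt
Reagents that add atoms: sodium chlorite [Na+].[O-]Cl=O
Why: Pinnick oxidation, selective for the aldehyde, with the scavenger alkene keeping hypochlorous acid away from C16=C17 and the buffer sparing the ketal.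

Step 15
Reactants: 19 carboxylic acid
Product: 20 methyl (2RS,3S)-5-Bic-2-methyl-3-[(2S)-2-methyl-5-oxo-2,5-dihydrofuran-2-yl]pentanoate
Conditions: KHCO3, MeI, DMF, rt
Reagents that add atoms: iodomethane CI
Why: Carboxylate O-alkylation (SN2), with a base too weak to enolise the ester or disturb the butenolide.

Step 16
Reactants: 20 butenolide ester (both C4 epimers)
Product: 23 (1S,5S,8S)-8-(2-Bic-ethyl)-1,5-dimethyl-6-oxabicyclo[3.2.1]oct-3-ene-2,7-dione, via bridged hemiketal alkoxide 21 (not isolated), via cyclohexenone C10 alkoxide 22 (not isolated)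
Conditions: KOtBu (1.1 equiv), 4 Å molecular sieves, THF (0.01 M), −40 to 0 °C; AcOH quench
Reagents that add atoms: none
Why: KOtBu converts both C4 epimers of 20 into one ester enolate, whose carbon swings over the butenolide plane and adds to the carbonyl C3 (6-exo-trig closure of carbocyclic ring A) to give the 1-oxido-7-oxabicyclo[2.2.1]heptene 21. Release of strain drives cleavage of the old C3–O bond to the cyclohexenone 22, whose tertiary C10 alkoxide adds to the C19 ester held 1,3 to it on the same face (5-exo-trig closure of the γ-lactone) and expels methoxide. The closest known reaction type is the Dieckmann (intramolecular Claisen) acylation of an ester enolate by a lactone carbonyl followed by translactonisation, an O-to-C acyl shift. The only new stereocentre, C4, is controlled by the existing C10–O bond: lactonisation is possible only when CO2Me sits on the oxygen-bearing face, and the other keto ester, having no acidic hydrogen between its carbonyl groups, returns by retro-Claisen cleavage through the bridged adduct until it leaves by the productive channel, while C5 and C10 carry no acidic hydrogen and stay as set in step 11. The step needs enolisation at C4 only and 1,2- rather than 1,4-attack: C10 is quaternary so the butenolide has no γ-hydrogen, C9 is masked as the ketal, and Michael closure onto C1 would need a four-membered ring. Low temperature, high dilution and sieves that take up methanol are meant to hold back retro-Michael loss of the furanolate, intermolecular addition and reopening of 23 by methoxide.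

Step 17
Reactants: 23 bridged enone lactone
Product: 24 (1S,5S,8S)-8-(2-Bic-ethyl)-1,5-dimethyl-6-oxabicyclo[3.2.1]octane-2,7-dione
Conditions: [(Ph3P)CuH]6, H2O, degassed toluene, rt
Reagents that add atoms: none
Why: Conjugate reduction with a phosphine-stabilised copper hydride, whose soft hydride adds only to the enone terminus C1 and leaves the isolated C16=C17 alkene, the lactone and the ketal untouched while water protonates the copper enolate.

Step 18
Reactants: 24 keto lactone
Product: 25 (1S,2S,5S,8S)-8-(2-Bic-ethyl)-2-hydroxy-1,5-dimethyl-6-oxabicyclo[3.2.1]octan-7-one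
Conditions: LiBH(s-Bu)3, THF, −78 °C; then pH 7 buffer
Reagents that add atoms: none
Why: Ketone reduction by a bulky trialkylborohydride, in which the C6 chain on C5 lies axially over ring A and blocks axial approach to C3, so hydride should enter along the equatorial line and leave the oxygen axial, anti to the lactone bridge (3S), with lactone and ketal inert at −78 °C.

Step 19
Reactants: 25 axial C3 alcohol
Product: 26 (1S,2S,5S,8S)-8-(2-Bic-ethyl)-1,5-dimethyl-7-oxo-6-oxabicyclo[3.2.1]octan-2-yl acetate
Conditions: Ac2O, DMAP, pyridine, rt to 40 °C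
Reagents that add atoms: acetic anhydride CC(=O)OC(C)=O
Why: DMAP-catalysed acylation, strong enough for a hindered axial secondary alcohol and without effect on C3 or on the other functions.

Step 20
Reactants: 26 acetate ketal
Product: 27 target, (1S,2S,5S,8S)-1,5-dimethyl-8-{2-[(1S,5R)-6-methylidene-2-oxobicyclo[3.2.1]octan-1-yl]ethyl}-7-oxo-6-oxabicyclo[3.2.1]octan-2-yl acetate
Conditions: pyridinium p-toluenesulfonate, acetone–H2O, 50 °C
Reagents that add atoms: water O
Why: Mild acid-catalysed ketal hydrolysis, the weak acid being chosen so that C16=C17 does not migrate into the ring and the acetate and lactone survive.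

Compound list
1 | ethyl acetoacetate | CCOC(=O)CC(C)=O | starting material
2 | allyl bromide | C=CCBr | starting material
3 | ethyl 3-oxohept-6-enoate | C=CCCC(=O)CC(=O)OCC | intermediate
4 | ethyl 2-allyl-3-oxohept-6-enoate (racemic) | C=CCCC(=O)C(CC=C)C(=O)OCC | intermediate
5 | racemic ethyl (1R*,5R*)-6-methylidene-2-oxobicyclo[3.2.1]octane-1-carboxylate | C=C1C[C@]2(C(=O)OCC)C[C@H]1CCC2=O.C=C1C[C@@]2(C(=O)OCC)C[C@@H]1CCC2=O | intermediate
6 | ethyl (1R,5R)-6-methylidene-2-oxobicyclo[3.2.1]octane-1-carboxylate | C=C1C[C@]2(C(=O)OCC)C[C@H]1CCC2=O | intermediate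
7 | ethyl (1R,5R)-6-methylidenespiro[bicyclo[3.2.1]octane-2,2'-[1,3]dioxolane]-1-carboxylate | C=C1C[C@]2(C(=O)OCC)C[C@H]1CCC23OCCO3 | intermediate
8 | (1R,5R)-6-methylidenespiro[bicyclo[3.2.1]octane-2,2'-[1,3]dioxolane]-1-carboxylic acid | C=C1C[C@]2(C(=O)O)C[C@H]1CCC23OCCO3 | intermediate
9 | methyl acrylate | C=CC(=O)OC | starting material
10 | methyl 3-Bic-propanoate | C=C1C[C@]2(CCC(=O)OC)C[C@H]1CCC23OCCO3 | intermediate
11 | 3-Bic-propanal | C=C1C[C@]2(CCC=O)C[C@H]1CCC23OCCO3 | intermediate
12 | (triphenylphosphoranylidene)acetaldehyde | O=CC=P(c1ccccc1)(c1ccccc1)c1ccccc1 | starting material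
13 | (E)-5-Bic-pent-2-enal | C=C1C[C@]2(CC/C=C/C=O)C[C@H]1CCC23OCCO3 | intermediate
14 | α-angelica lactone, 5-methylfuran-2(3H)-one | CC1=CCC(=O)O1 | starting material
15 | 5-methyl-2-(trimethylsilyloxy)furan | Cc1ccc(O[Si](C)(C)C)o1 | intermediate
16 | (3S)-5-Bic-3-[(2R)-2-methyl-5-oxo-2,5-dihydrofuran-2-yl]pentanal | C=C1C[C@]2(CC[C@H]([C@]3(C)C=CC(=O)O3)CC=O)C[C@H]1CCC24OCCO4 | intermediate
17 | (3S)-5-Bic-2-methylidene-3-[(2S)-2-methyl-5-oxo-2,5-dihydrofuran-2-yl]pentanal | C=C1C[C@]2(CC[C@H]([C@]3(C)C=CC(=O)O3)C(=C)C=O)C[C@H]1CCC24OCCO4 | intermediate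
18 | (2RS,3S)-5-Bic-2-methyl-3-[(2S)-2-methyl-5-oxo-2,5-dihydrofuran-2-yl]pentanal | C=C1C[C@]2(CC[C@H]([C@]3(C)C=CC(=O)O3)C(C)C=O)C[C@H]1CCC24OCCO4 | intermediate
19 | (2RS,3S)-5-Bic-2-methyl-3-[(2S)-2-methyl-5-oxo-2,5-dihydrofuran-2-yl]pentanoic acid | C=C1C[C@]2(CC[C@H]([C@]3(C)C=CC(=O)O3)C(C)C(=O)O)C[C@H]1CCC24OCCO4 | intermediate
20 | methyl (2RS,3S)-5-Bic-2-methyl-3-[(2S)-2-methyl-5-oxo-2,5-dihydrofuran-2-yl]pentanoate (key-step precursor) | C=C1C[C@]2(CC[C@H]([C@]3(C)C=CC(=O)O3)C(C)C(=O)OC)C[C@H]1CCC24OCCO4 | intermediate
21 | bridged hemiketal alkoxide: potassium 1-oxido-7-oxabicyclo[2.2.1]hept-2-ene with CO2Me exo and methyl endo on C4, H exo and chain endo on C5 | C=C1C[C@]2(CC[C@H]3[C@](C)(C(=O)OC)[C@@]4([O-])C=C[C@]3(C)O4)C[C@H]1CCC25OCCO5.[K+] | intermediate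
22 | cyclohexenone C10 alkoxide: potassium salt of the 4-hydroxycyclohex-2-enone bearing CO2Me and methyl on C4, ester cis to the C10 oxygen | C=C1C[C@]2(CC[C@H]3[C@](C)(C(=O)OC)C(=O)C=C[C@]3(C)[O-])C[C@H]1CCC24OCCO4.[K+] | intermediate
23 | (1S,5S,8S)-8-(2-Bic-ethyl)-1,5-dimethyl-6-oxabicyclo[3.2.1]oct-3-ene-2,7-dione (key-step product) | C=C1C[C@]2(CC[C@H]3[C@]4(C)C(=O)O[C@@]3(C)C=CC4=O)C[C@H]1CCC25OCCO5 | intermediate
24 | (1S,5S,8S)-8-(2-Bic-ethyl)-1,5-dimethyl-6-oxabicyclo[3.2.1]octane-2,7-dione | C=C1C[C@]2(CC[C@H]3[C@]4(C)C(=O)O[C@@]3(C)CCC4=O)C[C@H]1CCC25OCCO5 | intermediate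
25 | (1S,2S,5S,8S)-8-(2-Bic-ethyl)-2-hydroxy-1,5-dimethyl-6-oxabicyclo[3.2.1]octan-7-one | C=C1C[C@]2(CC[C@H]3[C@]4(C)C(=O)O[C@@]3(C)CC[C@@H]4O)C[C@H]1CCC25OCCO5 | intermediate
26 | (1S,2S,5S,8S)-8-(2-Bic-ethyl)-1,5-dimethyl-7-oxo-6-oxabicyclo[3.2.1]octan-2-yl acetate | C=C1C[C@]2(CC[C@H]3[C@]4(C)C(=O)O[C@@]3(C)CC[C@@H]4OC(C)=O)C[C@H]1CCC25OCCO5 | intermediate
27 | CNP0204681.1, (1S,2S,5S,8S)-1,5-dimethyl-8-{2-[(1S,5R)-6-methylidene-2-oxobicyclo[3.2.1]octan-1-yl]ethyl}-7-oxo-6-oxabicyclo[3.2.1]octan-2-yl acetate | C=C1C[C@]2(CC[C@H]3[C@]4(C)C(=O)O[C@@]3(C)CC[C@@H]4OC(C)=O)C[C@H]1CCC2=O | target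

Total step count: 20. Longest linear sequence: 19 steps (1 to 27 through steps 1–9 and 11–20); step 10 is the only side branch.

Steps most likely to fail

1. Step 16.
- What may go wrong: retro-Michael cleavage of the C5–C10 bond from the C4 enolate, stalling before the strained bridged adduct is reached, or reopening of the non-enolisable β-keto lactone by the liberated methoxide.
- Fallback, from 20 back to 23: the two acyl transfers are run in reverse order and the C-acylation is made irreversible.
- MeNH(OMe)·HCl and i-PrMgCl in THF at −20 °C open the butenolide at C3, and the magnesium C10 alkoxide closes onto the C19 ester. This gives the γ-lactone (Z)-Weinreb enamide F1.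
- LiN(SiMe3)2 in THF at −78 °C then forms the lactone enolate at C4. It can reach the amide carbonyl only on the face that carries C1.
- The chelated tetrahedral adduct lasts until the acidic quench, so 23 is never exposed to an alkoxide.

2. Step 11.
- What may go wrong: poor syn/anti selectivity at C10, slow turnover at low temperature, or protodesilylation of the furan before addition.
- Fallback, from 13 and 14 back to 16: the silyl dienol ether and the imidazolidinone are given up in favour of a direct vinylogous Michael addition of α-angelica lactone 14 itself.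
- The conditions are (R)-2-[diphenyl(trimethylsilyloxy)methyl]pyrrolidine (20 mol%) and benzoic acid in toluene at rt.
- The bulky side arm again leaves the Si face of C5 open. The free dienol is organised differently from the silyl ether, which gives a second chance for the C10 topicity. The C10 epimers are separated by chromatography.
- No new compound arises.

3. Step 7.
- What may go wrong: sluggish oxidation and decarboxylation of the hindered bridgehead carboxylate, or telomerisation of the acrylate.
- Fallback, from 7 back to 10: a polar two-carbon homologation.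
- LiAlH4 in THF gives the neopentyl alcohol F2.
- Dess–Martin periodinane gives the aldehyde F3.
- Horner–Wadsworth–Emmons reaction with trimethyl phosphonoacetate and NaH gives the (E)-enoate F4.
- Conjugate reduction with [(Ph3P)CuH]6 in wet toluene, which spares C16=C17, gives 10.

Further compounds
F1 | step 16 | γ-lactone (Z)-Weinreb enamide: C19–O–C10 γ-butyrolactone (C4 epimers) bearing on C10 methyl and (Z)-CH=CH–C(O)N(OMe)Me, on C5 the 2-Bic-ethyl chain | C=C1C[C@]2(CC[C@H]3C(C)C(=O)O[C@@]3(C)/C=C\C(=O)N(C)OC)C[C@H]1CCC24OCCO4
F0 | step 11 | none | none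
F2 | step 7 | [(1S,5R)-6-methylidenespiro[bicyclo[3.2.1]octane-2,2'-[1,3]dioxolan]-1-yl]methanol | C=C1C[C@]2(CO)C[C@H]1CCC23OCCO3
F3 | step 7 | (1S,5R)-6-methylidenespiro[bicyclo[3.2.1]octane-2,2'-[1,3]dioxolane]-1-carbaldehyde | C=C1C[C@]2(C=O)C[C@H]1CCC23OCCO3
F4 | step 7 | methyl (E)-3-Bic-prop-2-enoate | C=C1C[C@]2(/C=C/C(=O)OC)C[C@H]1CCC23OCCO3
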